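## Retrosynthetic overview

1. Target ⇐ acetylation of the C2 alcohol of a ten-membered allylic alcohol ⇐ CrCl2/NiCl2 (Nozaki–Hiyama–Kishi) closure of C1–C2 in an E-alkenyl iodide/aldehyde seco compound.
2. Seco compound ⇐ C6–C7 bond by intermolecular zinc-mediated carbonyl allylation of a cis-2,3-epoxy aldehyde (fragment B: C2–C6, C15) with an (S)-5-substituted 3-(bromomethyl)butenolide (fragment A: C7–C14, C1). This one step sets C6 and C7 and turns the butenolide into the α-methylene-γ-lactone.
3. Fragment A ⇐ butenolide by ring-closing metathesis ⇐ (S)-epichlorohydrin (C8), trimethylsilylacetylene, Negishi carboalumination (E-C1=C10).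
4. Fragment B ⇐ Sharpless epoxidation (C4, C5) of a Z-allylic alcohol ⇐ cuprate addition to an ynoate made from but-3-yn-1-ol.
5. Ring order: five-membered lactone (in fragment A) and oxirane (in fragment B) first, ten-membered carbocycle last.

Assumption: the SMILES is read as (2S,4R,5S,6S,7R,8S) with E-C1=C10 and a cis-4,5-oxirane; germacrane numbering (C12 lactone carbonyl on O8, C13 exocyclic methylene, C14 on C10, C15 on C4) is used for all intermediates, and TBS = tert-butyldimethylsilyl.

## Route

**Fragment A**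

Step 1
Reactants: 1 (S)-epichlorohydrin; 2 trimethylsilylacetylene
Product: 4 (S)-1-chloro-5-(trimethylsilyl)pent-4-yn-2-ol, via lithium (trimethylsilyl)acetylide 3 (not isolated)
Conditions: 2, n-BuLi, THF, −78 °C; BF3·OEt2; then 1, −78 °C
Reagents that add atoms: none
Why: Yamaguchi–Hirao alkynylation: the BF3-activated epoxide is opened by the acetylide only at its unsubstituted CH2, so the stereocentre (future C8) is carried over unchanged and the chloride is kept for the next step.

Step 2
Reactants: 4 (S)-1-chloro-5-(trimethylsilyl)pent-4-yn-2-ol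
Product: 6 (S)-6-(trimethylsilyl)hex-1-en-5-yn-3-ol, via epoxide 5 (not isolated)
Conditions: Me3S+ I− (4 equiv), n-BuLi (3.8 equiv), THF, −20 °C → rt
Reagents that add atoms: trimethylsulfonium iodide (as dimethylsulfonium methylide), C[S+](C)C.[I-]
Why: Sulfonium-ylide one-carbon homologation (Alcaraz–Mioskowski): excess ylide closes the chlorohydrin to epoxide 5, opens it at CH2, and the β-alkoxy sulfonium salt loses Me2S by ylide-mediated elimination, giving the vinyl carbinol with the C–O stereocentre untouched.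

Step 3
Reactants: 6 (S)-6-(trimethylsilyl)hex-1-en-5-yn-3-ol
Product: 7 (S)-hex-1-en-5-yn-3-ol
Conditions: K2CO3, MeOH, rt (volatile product, concentrated cold)
Reagents that add atoms: none
Why: Base-catalysed protodesilylation of the alkynylsilane in methanol; no other group reacts.

Step 4
Reactants: 7 (S)-hex-1-en-5-yn-3-ol
Product: 9 (S,E)-6-iodo-5-methylhexa-1,5-dien-3-ol, via alkenylalane 8 (not isolated)
Conditions: AlMe3 (3 equiv), Cp2ZrCl2 (0.25 equiv), CH2Cl2, 0 °C → rt; then I2, THF, −30 → 0 °C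
Reagents that add atoms: trimethylaluminium, C[Al](C)C; iodine, [I][I]
Why: Negishi zirconium-catalysed carboalumination adds Me and Al syn across the terminal alkyne with Al on the terminal carbon (the alkoxide assists, the monosubstituted alkene is inert), and iodinolysis with retention fixes the E-alkenyl iodide (future C1=C10).

Step 5
Reactants: 10 methyl 2-(hydroxymethyl)acrylate
Product: 11 methyl 2-{[(tert-butyldimethylsilyl)oxy]methyl}acrylate
Conditions: TBSCl, imidazole, CH2Cl2, 0 °C → rt
Reagents that add atoms: tert-butyldimethylsilyl chloride, CC(C)(C)[Si](C)(C)Cl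
Why: Standard imidazole-promoted silylation of the primary alcohol.

Step 6
Reactants: 11 methyl 2-{[(tert-butyldimethylsilyl)oxy]methyl}acrylate
Product: 12 2-{[(tert-butyldimethylsilyl)oxy]methyl}acrylic acid
Conditions: LiOH, THF/H2O, 0 °C → rt; then 1 M HCl to pH 4, 0 °C
Reagents that add atoms: lithium hydroxide (hydroxide oxygen), [Li+].[OH-]
Why: Saponification of the unhindered methyl ester; the primary silyl ether survives cold LiOH and a brief pH 4 work-up.

Step 7
Reactants: 9 (S,E)-6-iodo-5-methylhexa-1,5-dien-3-ol; 12 2-{[(tert-butyldimethylsilyl)oxy]methyl}acrylic acid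
Product: 13 (S,E)-6-iodo-5-methylhexa-1,5-dien-3-yl 2-{[(tert-butyldimethylsilyl)oxy]methyl}acrylate
Conditions: DCC, DMAP (cat.), CH2Cl2, 0 °C → rt
Reagents that add atoms: none
Why: Steglich esterification (carbodiimide activation, DMAP acyl transfer) acylates the secondary allylic alcohol on oxygen with retention at C8.

Step 8
Reactants: 13 (S,E)-6-iodo-5-methylhexa-1,5-dien-3-yl 2-{[(tert-butyldimethylsilyl)oxy]methyl}acrylate
Product: 14 (S)-3-{[(tert-butyldimethylsilyl)oxy]methyl}-5-[(E)-3-iodo-2-methylprop-2-en-1-yl]furan-2(5H)-one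
Conditions: second-generation Grubbs catalyst RuCl2(H2IMes)(PCy3)(=CHPh) (10 mol %), toluene (5 mM), 80 °C
Reagents that add atoms: none
Why: Ring-closing metathesis of the terminal vinyl group onto the 1,1-disubstituted acrylate forms the five-membered butenolide with loss of ethylene, while the trisubstituted alkenyl iodide is too hindered and electron-poor to engage the ruthenium carbene.

Step 9
Reactants: 14 (S)-3-{[(tert-butyldimethylsilyl)oxy]methyl}-5-[(E)-3-iodo-2-methylprop-2-en-1-yl]furan-2(5H)-one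
Product: 15 (S)-3-(hydroxymethyl)-5-[(E)-3-iodo-2-methylprop-2-en-1-yl]furan-2(5H)-one
Conditions: HF·pyridine, pyridine, THF, 0 °C → rt
Reagents that add atoms: none
Why: Acidic fluoride desilylation frees the primary allylic alcohol without exposing the γ-proton of the butenolide to base.

Step 10
Reactants: 15 (S)-3-(hydroxymethyl)-5-[(E)-3-iodo-2-methylprop-2-en-1-yl]furan-2(5H)-one
Product: 16 (S)-3-(bromomethyl)-5-[(E)-3-iodo-2-methylprop-2-en-1-yl]furan-2(5H)-one
Conditions: CBr4, PPh3, CH2Cl2, 0 °C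
Reagents that add atoms: carbon tetrabromide, BrC(Br)(Br)Br
Why: Appel bromination converts the primary allylic alcohol into the bromide under neutral conditions.

**Fragment B**

Step 11
Reactants: 17 but-3-yn-1-ol
Product: 18 (but-3-yn-1-yloxy)(tert-butyl)dimethylsilane
Conditions: TBSCl, imidazole, DMF, rt
Reagents that add atoms: tert-butyldimethylsilyl chloride, CC(C)(C)[Si](C)(C)Cl
Why: Standard silylation of the primary alcohol; this ether later carries C2 through the coupling.

Step 12
Reactants: 18 (but-3-yn-1-yloxy)(tert-butyl)dimethylsilane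
Product: 20 methyl 5-[(tert-butyldimethylsilyl)oxy]pent-2-ynoate, via lithium acetylide 19 (not isolated)
Conditions: n-BuLi, THF, −78 °C; then ClCO2Me, −78 → 0 °C
Reagents that add atoms: methyl chloroformate, COC(=O)Cl
Why: Deprotonation of the terminal alkyne and C-acylation of the acetylide with the chloroformate.

Step 13
Reactants: 20 methyl 5-[(tert-butyldimethylsilyl)oxy]pent-2-ynoate
Product: 21 methyl (Z)-5-[(tert-butyldimethylsilyl)oxy]-3-methylpent-2-enoate
Conditions: Me2CuLi (CuI + 2 MeLi), THF, −78 °C; MeOH then aq. NH4Cl at −78 °C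
Reagents that add atoms: lithium dimethylcuprate (from MeLi and CuI), [Li+].C[Cu-]C
Why: Syn-carbocupration of the ynoate at −78 °C with cold protonation (Corey–Katzenellenbogen conjugate addition) places the new methyl trans to the ester and the silyloxyethyl chain cis to it, giving the Z-enoate needed for the cis-oxirane.

Step 14
Reactants: 21 methyl (Z)-5-[(tert-butyldimethylsilyl)oxy]-3-methylpent-2-enoate
Product: 22 (Z)-5-[(tert-butyldimethylsilyl)oxy]-3-methylpent-2-en-1-ol
Conditions: i-Bu2AlH (2.2 equiv), CH2Cl2, −78 °C; aq. KNaC4H4O6 work-up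
Reagents that add atoms: none
Why: 1,2-Reduction of the enoate with i-Bu2AlH gives the allylic alcohol without touching the alkene geometry or the silyl ether.

Step 15
Reactants: 22 (Z)-5-[(tert-butyldimethylsilyl)oxy]-3-methylpent-2-en-1-ol
Product: 23 {(2S,3R)-3-[2-(tert-butyldimethylsilyloxy)ethyl]-3-methyloxiran-2-yl}methanol
Conditions: Ti(OiPr)4 (10 mol %), L-(+)-diethyl tartrate (12 mol %), t-BuOOH, 4 Å molecular sieves, CH2Cl2, −20 °C
Reagents that add atoms: tert-butyl hydroperoxide, CC(C)(C)OO
Why: Sharpless asymmetric epoxidation: as for nerol, the L-(+)-tartrate titanium catalyst delivers oxygen to the face that gives the (2S,3R)-epoxy alcohol, and syn addition to the Z-alkene makes the cis-oxirane, setting C4 (R) and C5 (S) of the target.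

Step 16
Reactants: 23 {(2S,3R)-3-[2-(tert-butyldimethylsilyloxy)ethyl]-3-methyloxiran-2-yl}methanol
Product: 24 (2R,3R)-3-[2-(tert-butyldimethylsilyloxy)ethyl]-3-methyloxirane-2-carbaldehyde
Conditions: Dess–Martin periodinane, pyridine, CH2Cl2, 0 °C → rt
Reagents that add atoms: none
Why: Dess–Martin oxidation under buffered conditions gives the α,β-epoxy aldehyde, whose α-stereocentre is an oxirane carbon and cannot epimerise.

**Coupling and endgame**

Step 17
Reactants: 16 (S)-3-(bromomethyl)-5-[(E)-3-iodo-2-methylprop-2-en-1-yl]furan-2(5H)-one (fragment A); 24 (2R,3R)-3-[2-(tert-butyldimethylsilyloxy)ethyl]-3-methyloxirane-2-carbaldehyde (fragment B)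
Product: 26 (4S,5S)-4-[(S)-hydroxy{(2S,3R)-3-[2-(tert-butyldimethylsilyloxy)ethyl]-3-methyloxiran-2-yl}methyl]-5-[(E)-3-iodo-2-methylprop-2-en-1-yl]-3-methylidenedihydrofuran-2(3H)-one, via allylzinc bromide 25 (not isolated)
Conditions: Zn dust, THF/sat. aq. NH4Cl (5:1), 0 °C → rt
Reagents that add atoms: none
Why: Barbier-type carbonyl allylation: zinc inserts into the allylic C–Br bond and allylzinc 25 adds through its γ-carbon (C7) in a closed chair transition state, on the butenolide face anti to the C8 side chain (7,8-trans), with the ring-locked E-type geometry giving the 6,7-relationship of the target and with attack on the Felkin–Anh face of the epoxy aldehyde (anti to the oxirane C–O), a matched pairing that sets C6 (S) and C7 and moves the double bond to the exocyclic position.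

Step 18
Reactants: 26 allylation adduct (C6 alcohol)
Product: 27 (S)-{(2S,3R)-3-[2-(tert-butyldimethylsilyloxy)ethyl]-3-methyloxiran-2-yl}{(2S,3R)-2-[(E)-3-iodo-2-methylprop-2-en-1-yl]-4-methylidene-5-oxotetrahydrofuran-3-yl}methyl acetate
Conditions: Ac2O, pyridine, DMAP (cat.), CH2Cl2, 0 °C
Reagents that add atoms: acetic anhydride, CC(=O)OC(C)=O
Why: DMAP-catalysed acetylation of the secondary alcohol is fast enough to forestall translactonisation onto O6 and installs the C6 acetate of the target with retention.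

Step 19
Reactants: 27 C6 acetate with C2 silyl ether
Product: 28 (S)-[(2S,3R)-3-(2-hydroxyethyl)-3-methyloxiran-2-yl]{(2S,3R)-2-[(E)-3-iodo-2-methylprop-2-en-1-yl]-4-methylidene-5-oxotetrahydrofuran-3-yl}methyl acetate
Conditions: HF·pyridine, excess pyridine, THF, 0 °C → rt
Reagents that add atoms: none
Why: Pyridine-buffered HF cleaves the primary silyl ether while the acetate, the lactone and the oxirane are left intact.

Step 20
Reactants: 28 primary alcohol (C2)
Product: 29 (S)-[(2S,3R)-3-methyl-3-(2-oxoethyl)oxiran-2-yl]{(2S,3R)-2-[(E)-3-iodo-2-methylprop-2-en-1-yl]-4-methylidene-5-oxotetrahydrofuran-3-yl}methyl acetate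
Conditions: Dess–Martin periodinane, pyridine, CH2Cl2, 0 °C; crude aldehyde used at once
Reagents that add atoms: none
Why: Dess–Martin oxidation in a buffered, non-basic medium gives the β,γ-epoxy aldehyde, which is used immediately and unpurified because base or silica would open the oxirane by E1cB elimination.

Step 21
Reactants: 29 alkenyl iodide/aldehyde seco compound
Product: 31 (1(10)E,2S,4R,5S,6S,7R,8S)-6-acetoxy-4,5-epoxy-2-hydroxygermacra-1(10),11(13)-dien-12,8-olide, via alkenylchromium dichloride 30 (not isolated)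
Conditions: CrCl2 (10 equiv), NiCl2 (cat.), degassed DMSO (3 mM, slow addition of 29), rt
Reagents that add atoms: none
Why: Nozaki–Hiyama–Kishi reaction: zerovalent nickel formed in situ inserts into the C–I bond, transmetallation gives the alkenyl trivalent-chromium species 30, which adds only to the aldehyde with retention of the E geometry under high dilution, and C2 is set under substrate control, the chromium alkoxide being expected on the outer, pseudo-equatorial side of the forming ring, which corresponds to the (2S)-alcohol.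

Step 22
Reactants: 31 macrocyclic C2 alcohol
Product: 32 (1(10)E,2S,4R,5S,6S,7R,8S)-2,6-diacetoxy-4,5-epoxygermacra-1(10),11(13)-dien-12,8-olide (target)
Conditions: Ac2O, pyridine, DMAP (cat.), CH2Cl2, 0 °C → rt
Reagents that add atoms: acetic anhydride, CC(=O)OC(C)=O
Why: DMAP-catalysed acetylation of the secondary allylic alcohol with retention completes the target.

## Compound list

1 | (S)-epichlorohydrin | ClC[C@@H]1CO1 | starting material
2 | trimethylsilylacetylene | C#C[Si](C)(C)C | starting material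
3 | lithium (trimethylsilyl)acetylide | [Li]C#C[Si](C)(C)C | intermediate (not isolated)
4 | (S)-1-chloro-5-(trimethylsilyl)pent-4-yn-2-ol | ClC[C@@H](O)CC#C[Si](C)(C)C | intermediate
5 | (S)-2-[3-(trimethylsilyl)prop-2-yn-1-yl]oxirane | C1O[C@H]1CC#C[Si](C)(C)C | intermediate (not isolated)
6 | (S)-6-(trimethylsilyl)hex-1-en-5-yn-3-ol | C=C[C@@H](O)CC#C[Si](C)(C)C | intermediate
7 | (S)-hex-1-en-5-yn-3-ol | C=C[C@@H](O)CC#C | intermediate
8 | dimethylaluminium (S,E)-6-(dimethylalumanyl)-5-methylhexa-1,5-dien-3-olate | C=C[C@@H](O[Al](C)C)C/C(C)=C/[Al](C)C | intermediate (not isolated)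
9 | (S,E)-6-iodo-5-methylhexa-1,5-dien-3-ol | C=C[C@@H](O)C/C(C)=C/I | intermediate
10 | methyl 2-(hydroxymethyl)acrylate | C=C(CO)C(=O)OC | starting material
11 | methyl 2-{[(tert-butyldimethylsilyl)oxy]methyl}acrylate | C=C(CO[Si](C)(C)C(C)(C)C)C(=O)OC | intermediate
12 | 2-{[(tert-butyldimethylsilyl)oxy]methyl}acrylic acid | C=C(CO[Si](C)(C)C(C)(C)C)C(=O)O | intermediate
13 | (S,E)-6-iodo-5-methylhexa-1,5-dien-3-yl 2-{[(tert-butyldimethylsilyl)oxy]methyl}acrylate | C=C[C@@H](OC(=O)C(=C)CO[Si](C)(C)C(C)(C)C)C/C(C)=C/I | intermediate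
14 | (S)-3-{[(tert-butyldimethylsilyl)oxy]methyl}-5-[(E)-3-iodo-2-methylprop-2-en-1-yl]furan-2(5H)-one | O=C1O[C@@H](C/C(C)=C/I)C=C1CO[Si](C)(C)C(C)(C)C | intermediate
15 | (S)-3-(hydroxymethyl)-5-[(E)-3-iodo-2-methylprop-2-en-1-yl]furan-2(5H)-one | O=C1O[C@@H](C/C(C)=C/I)C=C1CO | intermediate
16 | (S)-3-(bromomethyl)-5-[(E)-3-iodo-2-methylprop-2-en-1-yl]furan-2(5H)-one | O=C1O[C@@H](C/C(C)=C/I)C=C1CBr | intermediate
17 | but-3-yn-1-ol | C#CCCO | starting material
18 | (but-3-yn-1-yloxy)(tert-butyl)dimethylsilane | C#CCCO[Si](C)(C)C(C)(C)C | intermediate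
19 | lithium acetylide of 18 | [Li]C#CCCO[Si](C)(C)C(C)(C)C | intermediate (not isolated)
20 | methyl 5-[(tert-butyldimethylsilyl)oxy]pent-2-ynoate | COC(=O)C#CCCO[Si](C)(C)C(C)(C)C | intermediate
21 | methyl (Z)-5-[(tert-butyldimethylsilyl)oxy]-3-methylpent-2-enoate | COC(=O)/C=C(/C)CCO[Si](C)(C)C(C)(C)C | intermediate
22 | (Z)-5-[(tert-butyldimethylsilyl)oxy]-3-methylpent-2-en-1-ol | OC/C=C(/C)CCO[Si](C)(C)C(C)(C)C | intermediate
23 | {(2S,3R)-3-[2-(tert-butyldimethylsilyloxy)ethyl]-3-methyloxiran-2-yl}methanol | CC(C)(C)[Si](C)(C)OCC[C@@]1(C)O[C@H]1CO | intermediate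
24 | (2R,3R)-3-[2-(tert-butyldimethylsilyloxy)ethyl]-3-methyloxirane-2-carbaldehyde | CC(C)(C)[Si](C)(C)OCC[C@@]1(C)O[C@H]1C=O | intermediate
25 | {[(S)-5-((E)-3-iodo-2-methylprop-2-en-1-yl)-2-oxo-2,5-dihydrofuran-3-yl]methyl}zinc bromide | O=C1O[C@@H](C/C(C)=C/I)C=C1C[Zn]Br | intermediate (not isolated)
26 | (4S,5S)-4-[(S)-hydroxy{(2S,3R)-3-[2-(tert-butyldimethylsilyloxy)ethyl]-3-methyloxiran-2-yl}methyl]-5-[(E)-3-iodo-2-methylprop-2-en-1-yl]-3-methylidenedihydrofuran-2(3H)-one | C=C1C(=O)O[C@@H](C/C(C)=C/I)[C@@H]1[C@H](O)[C@@H]2O[C@]2(C)CCO[Si](C)(C)C(C)(C)C | intermediate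
27 | (S)-{(2S,3R)-3-[2-(tert-butyldimethylsilyloxy)ethyl]-3-methyloxiran-2-yl}{(2S,3R)-2-[(E)-3-iodo-2-methylprop-2-en-1-yl]-4-methylidene-5-oxotetrahydrofuran-3-yl}methyl acetate | C=C1C(=O)O[C@@H](C/C(C)=C/I)[C@@H]1[C@H](OC(C)=O)[C@@H]2O[C@]2(C)CCO[Si](C)(C)C(C)(C)C | intermediate
28 | (S)-[(2S,3R)-3-(2-hydroxyethyl)-3-methyloxiran-2-yl]{(2S,3R)-2-[(E)-3-iodo-2-methylprop-2-en-1-yl]-4-methylidene-5-oxotetrahydrofuran-3-yl}methyl acetate | C=C1C(=O)O[C@@H](C/C(C)=C/I)[C@@H]1[C@H](OC(C)=O)[C@@H]2O[C@]2(C)CCO | intermediate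
29 | (S)-[(2S,3R)-3-methyl-3-(2-oxoethyl)oxiran-2-yl]{(2S,3R)-2-[(E)-3-iodo-2-methylprop-2-en-1-yl]-4-methylidene-5-oxotetrahydrofuran-3-yl}methyl acetate | C=C1C(=O)O[C@@H](C/C(C)=C/I)[C@@H]1[C@H](OC(C)=O)[C@@H]2O[C@]2(C)CC=O | intermediate
30 | alkenylchromium dichloride from 29 (CrCl2 group in place of iodine) | C=C1C(=O)O[C@@H](C/C(C)=C/[Cr](Cl)Cl)[C@@H]1[C@H](OC(C)=O)[C@@H]2O[C@]2(C)CC=O | intermediate (not isolated)
31 | (1(10)E,2S,4R,5S,6S,7R,8S)-6-acetoxy-4,5-epoxy-2-hydroxygermacra-1(10),11(13)-dien-12,8-olide | C=C1C(=O)O[C@H]2C/C(C)=C/[C@@H](O)C[C@@]3(C)O[C@H]3[C@@H](OC(C)=O)[C@H]12 | intermediate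
32 | (1(10)E,2S,4R,5S,6S,7R,8S)-2,6-diacetoxy-4,5-epoxygermacra-1(10),11(13)-dien-12,8-olide (CNP0270851.3) | C=C1C(=O)O[C@H]2C/C(C)=C/[C@@H](OC(C)=O)C[C@@]3(C)O[C@H]3[C@@H](OC(C)=O)[C@H]12 | target

## Step count and risks

Total: 22 steps. Longest linear sequence: 14 steps (1–4, 7–10, 17–22, from (S)-epichlorohydrin).

**Most likely to fail**

1. Step 21 (CrCl2/NiCl2 ring closure). The β,γ-epoxy aldehyde 29 is fragile, a ten-membered ring is being closed, and the C2 configuration rests on substrate control that is argued by analogy rather than known, so it is the least secure stereocentre of the route. The fallback sets out from 29. If the closure gives mainly the C2-epimeric alcohol, (1(10)E,2R,4R,5S,6S,7R,8S)-6-acetoxy-4,5-epoxy-2-hydroxygermacra-1(10),11(13)-dien-12,8-olide F1, this is not acetylated with retention. It is instead esterified under Mitsunobu conditions (AcOH, PPh3, DIAD, toluene, 0 °C), which inverts C2 by SN2 displacement and comes back to the route directly at the target 32.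

2. Step 17 (zinc Barbier coupling). The risks are incomplete facial control at C6/C7 in the aqueous medium, protonation of the allylzinc, and translactonisation of 26. The fallback sets out from bromide 16. Borylation with bis(pinacolato)diboron and Pd2(dba)3 (cat.) in DMSO at rt (the allylic bromide ionises far faster than the hindered alkenyl iodide reacts) gives (S)-5-[(E)-3-iodo-2-methylprop-2-en-1-yl]-3-[(4,4,5,5-tetramethyl-1,3,2-dioxaborolan-2-yl)methyl]furan-2(5H)-one F2. This isolable allylboronate is heated with aldehyde 24 in toluene at 80 °C. It reacts through the same closed six-membered transition state (Hoffmann/Hall-type allylboration) without water or zinc salts, and aqueous work-up of the borate comes back to the route at alcohol 26.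

3. Step 8 (metathesis to a trisubstituted butenolide bearing a bulky CH2OTBS group). The fallback sets out from alcohol 9. Acylation with acryloyl chloride (Et3N, CH2Cl2, −78 → 0 °C) gives (S,E)-6-iodo-5-methylhexa-1,5-dien-3-yl acrylate F3. Its ring-closing metathesis (RuCl2(H2IMes)(PCy3)(=CHPh), CH2Cl2, 40 °C) is the much easier disubstituted case and gives (S)-5-[(E)-3-iodo-2-methylprop-2-en-1-yl]furan-2(5H)-one F4. The hydroxymethyl group is then introduced by a selenolate-triggered Michael/aldol sequence (PhSeLi, THF, −78 °C; then monomeric formaldehyde), with the selenide adding anti to the C5 substituent, to give (3S,4R,5S)-3-(hydroxymethyl)-5-[(E)-3-iodo-2-methylprop-2-en-1-yl]-4-(phenylselanyl)dihydrofuran-2(3H)-one F5. Oxidation (H2O2, pyridine, CH2Cl2, 0 °C) and selenoxide syn-elimination restore the ring double bond and come back to the route at alcohol 15.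

## Further compounds

F1 | step 21 | (1(10)E,2R,4R,5S,6S,7R,8S)-6-acetoxy-4,5-epoxy-2-hydroxygermacra-1(10),11(13)-dien-12,8-olide | C=C1C(=O)O[C@H]2C/C(C)=C/[C@H](O)C[C@@]3(C)O[C@H]3[C@@H](OC(C)=O)[C@H]12
F2 | step 17 | (S)-5-[(E)-3-iodo-2-methylprop-2-en-1-yl]-3-[(4,4,5,5-tetramethyl-1,3,2-dioxaborolan-2-yl)methyl]furan-2(5H)-one | O=C1O[C@@H](C/C(C)=C/I)C=C1CB1OC(C)(C)C(C)(C)O1
F3 | step 8 | (S,E)-6-iodo-5-methylhexa-1,5-dien-3-yl acrylate | C=CC(=O)O[C@H](C=C)C/C(C)=C/I
F4 | step 8 | (S)-5-[(E)-3-iodo-2-methylprop-2-en-1-yl]furan-2(5H)-one | O=C1O[C@@H](C/C(C)=C/I)C=C1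
F5 | step 8 | (3S,4R,5S)-3-(hydroxymethyl)-5-[(E)-3-iodo-2-methylprop-2-en-1-yl]-4-(phenylselanyl)dihydrofuran-2(3H)-one | O=C1O[C@@H](C/C(C)=C/I)[C@H]([Se]c2ccccc2)[C@H]1CO
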